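Time separates the two products in these runs: the right-handed product trails the left-handed product.

| flask | left-handed substrate | right-handed substrate | reagent | remark | time |
|---|---|---|---|---|---|
| summer | 20 mM | 20 mM | 4.2 equiv (fed, over 10 min) | run made earlier |  |
| dawn | 20 mM | 20 mM | 6.6 equiv (fed, over 10 min) | run made earlier |  |
| midnight | 10 mM | 10 mM | 3 equiv (fed, over 10 min) | run made earlier |  |
| violet | 20 mM | 20 mM | 3.00 equiv (fed, over 10 min) |  | 10 min |
| amber | 20 mM | 20 mM | 3.00 equiv (fed, over 15 min) |  | 10 min |

| run | time / min | left-handed product / % | right-handed product / % |
|---|---|---|---|
| summer | 0.833 | 0.7 | 0 |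
| summer | 2.50 | 1.9 | 0.2 |
| summer | 4.00 | 4.0 | 1.7 |
| summer | 6.00 | 6.3 | 3.9 |
| summer | 10.0 | 11.3 | 8.4 |
| summer | 12.0 | 12.8 | 10.7 |
| dawn | 1.00 | 0.8 | 0 |
| dawn | 1.50 | 1.0 | 0.6 |
| dawn | 2.50 | 2.8 | 1.4 |
| dawn | 4.00 | 6.0 | 2.0 |
| dawn | 8.00 | 12.7 | 8.6 |
| dawn | 12.0 | 16.5 | 14.2 |
| midnight | 2.50 | 0.3 | 0 |
| midnight | 5.00 | 2.1 | 0.8 |
| midnight | 8.00 | 4.3 | 2.5 |
| midnight | 10.0 | 4.9 | 3.8 |
| midnight | 12.0 | 5.9 | 4.9 |

(readings scatter by 0.3 percentage points)

- reagent is single-handed; left-handed substrate and right-handed substrate are mirror images of each other, charged as a racemate, each of them at the stated concentration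
- percentages count the whole charge, also what has not yet gone in
- an excess is the difference of the two amounts in percent of their sum
- an excess is below zero if the other one leads
- the handed part of reagent does not stay in what it makes, so the products of the two hands are mirror images too

- which one finishes higher in excess of left-handed product over right-handed product in the product ("neither" within 2 percentage points) (violet / amber / neither)
- excess of left-handed product over right-handed product in the product at the end, violet
- excess of left-handed product over right-handed product in the product at the end, amber

Read the table one run at a time, near the end of the feed. In summer at 10.0 min, the gap between the products is 2.9 percentage points. The left-handed product has averaged 1.13 %/min, so the gap is worth 2.57 min of that rate. Call this the lag: the gap between the products divided by the mean rate of the left-handed product.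

Dawn takes reagent faster, and at 8.00 min it reads 2.58 min. Midnight at 10.0 min reads 2.24 min, but its gap is 1.1 points against a scatter of 0.3 points per reading, so it is a rough reading.

Now suppose the lag holds for the new flasks. If the left-handed product has run for time t, the right-handed product has run for t minus the lag. The rate cancels from the excess, which becomes the lag divided by t plus t minus the lag. My reckoning at 10 min is 14.7% for both violet and amber, so neither.

The forecast says neither, with 14.5% for violet and 15% for amber, close to my figure but not the same. Its ground is “The excess is independent of feed rate”.

The flasks give 15.2% for violet and 16.1% for amber, so the verdict is neither: they differ by 0.90 points, less than the margin of 2 points.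

    reagent + left-handed substrate → left-handed product (k = 2.80 /M/min)
    reagent + right-handed substrate → right-handed product (k = 0.0380 /M/min)
    left-handed substrate ⇌ achiral form (K = 1.20, k = 0.290 /min)
    right-handed substrate ⇌ achiral form (K = 1.20, k = 0.290 /min)
    achiral form → waste (k = 0.200 /min)
    left-handed product ⇌ right-handed product (k = 0.390 /min)

The excess does not show that violet holds 40.5% waste at 10 min, more than the 15.3% in both products. The lag times the mean rate gives a gap of 2.3 points for violet, where the flask shows 2.3 points. For amber it gives 1.6 points, where the flask shows 1.8 points. A later reading breaks the constant lag: at 40 min, after its feed ended at 15 min, amber shows 0.408%, where the lag gives 3.32%.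

Readings and results are simulated from invented constants.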